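**Retrosynthetic overview**
1. Target ⇐ 6‑O‑silyl, 9‑OH lactone enal (late methacrylation, last desilylation). The α‑methylene lactone and the enal come together from two 2‑(hydroxymethyl)vinyl groups by MnO2.
2. A C6 ketone is the hub: C7 side chain by α‑iodoenone Negishi coupling, C5 side chain by α′‑alkenylation, 8α‑OH by hydroxyl‑directed epoxidation and SmI2 opening, 6β‑OH by bulky hydride.
3. Enone ⇐ allylic oxidation of a cyclohexene; oxirane ⇐ chloromethyl ketone by CBS reduction and ring closure.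
4. Cyclohexene ⇐ catalytic enantioselective endo Diels–Alder reaction of (E)‑1‑silyloxybutadiene with methacrolein (sets C9 and C10).
5. Ring order: cyclohexene first, oxirane second, γ‑lactone last.

Locants in names follow elemane numbering: ring C10 (quaternary)–C9–C8–C7–C6–C5; C1/C2 are the oxirane carbons on C10; C4 (with C3, C15) sits on C5; C11 (with C13, C12) sits on C7. β is the ring face carrying the C10 methyl group, α the opposite face.

Assumption: the (S)‑diphenylprolinol‑derived oxazaborolidinium salt is taken to give the (1S,2R) adduct 7; if the facial sense is the other way, the mirror‑image salt is used and nothing else changes.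

**Step 1**
Reactants: 1 2,3‑dibromoprop‑1‑ene; 2 4‑methoxybenzyl alcohol
Product: 3 2‑bromoallyl 4‑methoxybenzyl ether
Conditions: NaH, THF/DMF, 0 °C → rt
Reagents that add atoms: none
Why: Williamson etherification; the alkoxide of 2 displaces the allylic bromide of 1 (SN2) and the vinylic C–Br bond is inert.

**Step 2**
Reactants: 4 (E)‑but‑2‑enal
Product: 5 (E)‑1‑(tert‑butyldimethylsilyloxy)buta‑1,3‑diene
Conditions: t‑BuMe2SiOTf, Et3N, Et2O, 0 °C → rt
Reagents that add atoms: tert‑butyldimethylsilyl trifluoromethanesulfonate, CC(C)(C)[Si](C)(C)OS(=O)(=O)C(F)(F)F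
Why: Soft γ‑enolisation and O‑silylation of the enal gives the silyl dienol ether, mainly as the E isomer (the minor Z isomer does not react in step 3).

**Step 3**
Reactants: 5 (E)‑1‑(tert‑butyldimethylsilyloxy)buta‑1,3‑diene; 6 methacrolein
Product: 7 (1S,2R)‑2‑(tert‑butyldimethylsilyloxy)‑1‑methylcyclohex‑3‑ene‑1‑carbaldehyde
Conditions: (S)‑3,3‑diphenyl‑1‑(2‑methylphenyl)tetrahydro‑1H,3H‑pyrrolo[1,2‑c][1,3,2]oxazaborole·HNTf2 (20 mol %), CH2Cl2, −78 °C
Reagents that add atoms: none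
Why: Oxazaborolidinium‑catalysed enantioselective Diels–Alder reaction; ortho regiochemistry and an endo formyl group give the cis CHO/OTBS adduct, setting C10 and C9 together.

**Step 4**
Reactants: 7 Diels–Alder aldehyde
Product: 8 chlorohydrins (both C1 epimers)
Conditions: ICH2Cl, MeLi·LiBr, THF, −78 °C; AcOH quench at −78 °C
Reagents that add atoms: chloroiodomethane, ClCI
Why: Addition of chloromethyllithium (carbenoid from I/Li exchange) to the non‑enolisable aldehyde brings in C2; the C1 configuration is erased in step 5.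

**Step 5**
Reactants: 8 chlorohydrins
Product: 9 chloromethyl ketone
Conditions: Dess–Martin periodinane, CH2Cl2, rt
Reagents that add atoms: none
Why: Dess–Martin oxidation of the secondary alcohol; the α‑carbon C10 is quaternary, so nothing can epimerise.

**Step 6**
Reactants: 9 chloromethyl ketone
Product: 12 (2R)‑oxiranyl cyclohexene, via catechol borate 10 (not isolated), via (1R)‑chlorohydrin 11 (not isolated)
Conditions: (R)‑1‑methyl‑3,3‑diphenyltetrahydro‑1H,3H‑pyrrolo[1,2‑c][1,3,2]oxazaborole (20 mol %), catecholborane, toluene, −78 → −40 °C; then MeOH, 2 M NaOH, 0 °C → rt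
Reagents that add atoms: none
Why: Corey–Bakshi–Shibata reduction (quaternary C10 as large group, CH2Cl as small group) sets C1 as R under reagent control, and base closes the chlorohydrin to the oxirane with retention at C1 (intramolecular Williamson reaction).

**Step 7**
Reactants: 12 oxiranyl cyclohexene
Product: 13 cyclohex‑7‑en‑6‑one
Conditions: Rh2(C6H10NO)4 [dirhodium tetrakis(caprolactamate), 1 mol %], t‑BuOOH (70 % aq.), K2CO3, CH2Cl2, rt
Reagents that add atoms: tert‑butyl hydroperoxide, CC(C)(C)OO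
Why: Radical allylic C–H oxidation at C6, the only allylic methylene, gives the enone without touching a stereocentre.

**Step 8**
Reactants: 13 enone; 3 2‑bromoallyl 4‑methoxybenzyl ether
Product: 15 5β‑alkenyl enone, via trimethylsilyl dienol ether 14 (not isolated)
Conditions: LiN(SiMe3)2, Me3SiCl, THF, −78 °C; then 3, Bu3SnF, PdCl2[P(o‑tolyl)3]2 (5 mol %), toluene, 90 °C
Reagents that add atoms: none
Why: Kosugi–Migita‑type Pd‑catalysed α‑alkenylation of the tin enolate made from 14; the C–C bond forms at C5 on the β face, anti to the α‑oxiranyl group on C10 and the α‑OTBS group, under non‑basic conditions.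

**Step 9**
Reactants: 15 5β‑alkenyl enone
Product: 16 7‑iodoenone
Conditions: I2, pyridine, CH2Cl2, 0 °C → rt
Reagents that add atoms: iodine, II
Why: Johnson α‑iodination of the enone (pyridine addition, iodination, elimination) functionalises C7 only.

**Step 10**
Reactants: 16 7‑iodoenone; 3 2‑bromoallyl 4‑methoxybenzyl ether
Product: 19 5β,7‑dialkenyl enone, via 2‑lithioallyl ether 17 (not isolated), via alkenylzinc chloride 18 (not isolated)
Conditions: 3, t‑BuLi (2 equiv), Et2O, −78 °C; ZnCl2, THF; then 16, Pd(PPh3)4 (5 mol %), THF, rt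
Reagents that add atoms: none
Why: Negishi cross‑coupling of the α‑iodoenone with the alkenylzinc reagent (Br/Li exchange, transmetalation) installs the C11–C13 unit.

**Step 11**
Reactants: 19 dialkenyl enone
Product: 20 9α‑hydroxy enone
Conditions: Bu4NF, AcOH, THF, 0 °C → rt
Reagents that add atoms: none
Why: Fluoride cleavage of the TBS ether, buffered to avoid enolising C5, frees the hydroxyl needed to direct step 12.

**Step 12**
Reactants: 20 9α‑hydroxy enone
Product: 21 7α,8α‑epoxy ketone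
Conditions: 30 % H2O2, NaOH (cat.), MeOH, −10 °C
Reagents that add atoms: hydrogen peroxide, OO
Why: Weitz–Scheffer nucleophilic epoxidation, directed syn by the C9 hydroxyl and anti to the axial C10 methyl, puts the new oxygen on the α face of C8.

**Step 13**
Reactants: 21 epoxy ketone
Product: 22 8α,9α‑dihydroxy ketone
Conditions: SmI2, THF/MeOH, −90 °C
Reagents that add atoms: none
Why: SmI2 reductive opening of the α,β‑epoxy ketone breaks the C7–O bond; axial protonation of the samarium enolate leaves the C7 side chain equatorial (β) and the C8 hydroxyl α.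

**Step 14**
Reactants: 22 dihydroxy ketone
Product: 23 6β,8α,9α‑triol
Conditions: LiBH(s‑Bu)3, THF, −78 °C; then H2O
Reagents that add atoms: none
Why: Bulky‑hydride reduction; equatorial attack (the axial path is blocked by the axial C10 methyl) gives the axial 6β‑alcohol, cis to both flanking side chains.

**Step 15**
Reactants: 23 triol
Product: 26 6β‑triethylsilyloxy 8α,9α‑diol, via 8,9‑phenylboronate 24 (not isolated), via silylated phenylboronate 25 (not isolated)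
Conditions: PhB(OH)2, MgSO4, CH2Cl2, rt; then 2,6‑lutidine, Et3SiOTf, −78 → −20 °C; then pinacol, MeOH, rt
Reagents that add atoms: triethylsilyl trifluoromethanesulfonate, CC[Si](CC)(CC)OS(=O)(=O)C(F)(F)F
Why: Transient protection: the cis‑8,9‑diol is masked as a cyclic boronate so that silylation occurs only at O6, and transesterification to pinacol frees the diol again.

**Step 16**
Reactants: 26 silyl ether diol
Product: 27 tetraol
Conditions: DDQ (2,3‑dichloro‑5,6‑dicyano‑1,4‑benzoquinone), CH2Cl2/pH 7 buffer, 0 °C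
Reagents that add atoms: none
Why: Oxidative cleavage of both PMB ethers (hydride abstraction, hydrolysis of the oxocarbenium ion).

**Step 17**
Reactants: 27 tetraol
Product: 30 9α‑hydroxy lactone enal, via dialdehyde 28 (not isolated), via lactol 29 (not isolated)
Conditions: MnO2 (activated, excess), CH2Cl2, rt
Reagents that add atoms: none
Why: MnO2 allylic oxidation and oxidative lactonisation; the C12 aldehyde is trapped by the 8α‑OH as a lactol and oxidised on to the trans‑fused α‑methylene lactone, while C15 stops at the enal because O6 is silylated.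

**Step 18**
Reactants: 30 hydroxy lactone enal
Product: 31 9α‑methacrylate
Conditions: methacrylic anhydride, Et3N, 4‑(dimethylamino)pyridine (0.3 equiv), CH2Cl2, rt
Reagents that add atoms: methacrylic anhydride, CC(=C)C(=O)OC(=O)C(C)=C
Why: Nucleophile‑catalysed acylation (Steglich type) of the only free hydroxyl, at C9.

**Step 19**
Reactants: 31 silyl‑protected methacrylate
Product: 32 CNP0124638.2
Conditions: HF·pyridine, pyridine, THF, 0 °C → rt
Reagents that add atoms: none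
Why: Buffered fluoride desilylation of the C6 silyl ether; the oxirane, the lactone and the three Michael acceptors are expected to survive at this pH, giving the target.

**Compound list**
1 | 2,3‑dibromoprop‑1‑ene | C=C(Br)CBr | starting material
2 | 4‑methoxybenzyl alcohol | COc1ccc(CO)cc1 | starting material
3 | 2‑bromoallyl 4‑methoxybenzyl ether (1‑{[(2‑bromoprop‑2‑en‑1‑yl)oxy]methyl}‑4‑methoxybenzene) | C=C(Br)COCc1ccc(OC)cc1 | intermediate
4 | (E)‑but‑2‑enal (crotonaldehyde) | C/C=C/C=O | starting material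
5 | (E)‑1‑(tert‑butyldimethylsilyloxy)buta‑1,3‑diene | C=C/C=C/O[Si](C)(C)C(C)(C)C | intermediate
6 | 2‑methylprop‑2‑enal (methacrolein) | C=C(C)C=O | starting material
7 | (1S,2R)‑2‑(tert‑butyldimethylsilyloxy)‑1‑methylcyclohex‑3‑ene‑1‑carbaldehyde (9α‑OTBS, 10β‑Me, 10α‑CHO) | C[C@@]1(C=O)[C@H](O[Si](C)(C)C(C)(C)C)C=CCC1 | intermediate
8 | 10α‑(2‑chloro‑1‑hydroxyethyl)‑10β‑methyl‑9α‑(tert‑butyldimethylsilyloxy)cyclohex‑7‑ene, both C1 epimers | C[C@@]1(C(O)CCl)[C@H](O[Si](C)(C)C(C)(C)C)C=CCC1 | intermediate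
9 | 10α‑(chloroacetyl)‑10β‑methyl‑9α‑(tert‑butyldimethylsilyloxy)cyclohex‑7‑ene | C[C@@]1(C(=O)CCl)[C@H](O[Si](C)(C)C(C)(C)C)C=CCC1 | intermediate
10 | O‑(1,3,2‑benzodioxaborol‑2‑yl) ether of (1R)‑chlorohydrin 11 | C[C@@]1([C@@H](OB2Oc3ccccc3O2)CCl)[C@H](O[Si](C)(C)C(C)(C)C)C=CCC1 | intermediate
11 | 10α‑[(1R)‑2‑chloro‑1‑hydroxyethyl]‑10β‑methyl‑9α‑(tert‑butyldimethylsilyloxy)cyclohex‑7‑ene | C[C@@]1([C@@H](O)CCl)[C@H](O[Si](C)(C)C(C)(C)C)C=CCC1 | intermediate
12 | 10β‑methyl‑10α‑[(2R)‑oxiran‑2‑yl]‑9α‑(tert‑butyldimethylsilyloxy)cyclohex‑7‑ene | C[C@@]1([C@@H]2CO2)[C@H](O[Si](C)(C)C(C)(C)C)C=CCC1 | intermediate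
13 | 10β‑methyl‑10α‑[(2R)‑oxiran‑2‑yl]‑9α‑(tert‑butyldimethylsilyloxy)cyclohex‑7‑en‑6‑one | C[C@@]1([C@@H]2CO2)[C@H](O[Si](C)(C)C(C)(C)C)C=CC(=O)C1 | intermediate
14 | 6‑(trimethylsilyloxy)cyclohexa‑5,7‑diene derived from 13 (silyl dienol ether) | C[C@@]1([C@@H]2CO2)[C@H](O[Si](C)(C)C(C)(C)C)C=CC(O[Si](C)(C)C)=C1 | intermediate
15 | 5β‑[3‑(4‑methoxybenzyloxy)prop‑1‑en‑2‑yl] derivative of enone 13 | C[C@@]1([C@@H]2CO2)[C@H](O[Si](C)(C)C(C)(C)C)C=CC(=O)[C@H]1C(=C)COCc1ccc(OC)cc1 | intermediate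
16 | 7‑iodo derivative of 15 | C[C@@]1([C@@H]2CO2)[C@H](O[Si](C)(C)C(C)(C)C)C=C(I)C(=O)[C@H]1C(=C)COCc1ccc(OC)cc1 | intermediate
17 | [3‑(4‑methoxybenzyloxy)prop‑1‑en‑2‑yl]lithium | [Li]C(=C)COCc1ccc(OC)cc1 | intermediate
18 | [3‑(4‑methoxybenzyloxy)prop‑1‑en‑2‑yl]zinc chloride | Cl[Zn]C(=C)COCc1ccc(OC)cc1 | intermediate
19 | 5β,7‑bis[3‑(4‑methoxybenzyloxy)prop‑1‑en‑2‑yl]‑10β‑methyl‑10α‑[(2R)‑oxiran‑2‑yl]‑9α‑(tert‑butyldimethylsilyloxy)cyclohex‑7‑en‑6‑one | C[C@@]1([C@@H]2CO2)[C@H](O[Si](C)(C)C(C)(C)C)C=C(C(=C)COCc2ccc(OC)cc2)C(=O)[C@H]1C(=C)COCc1ccc(OC)cc1 | intermediate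
20 | 9α‑hydroxy analogue of 19 | C[C@@]1([C@@H]2CO2)[C@H](O)C=C(C(=C)COCc2ccc(OC)cc2)C(=O)[C@H]1C(=C)COCc1ccc(OC)cc1 | intermediate
21 | 7α,8α‑epoxide of 20 (C7 side chain β) | C[C@@]1([C@@H]2CO2)[C@H](O)[C@@H]3O[C@]3(C(=C)COCc2ccc(OC)cc2)C(=O)[C@H]1C(=C)COCc1ccc(OC)cc1 | intermediate
22 | 8α,9α‑dihydroxy‑5β,7β‑bis[3‑(4‑methoxybenzyloxy)prop‑1‑en‑2‑yl]‑10β‑methyl‑10α‑[(2R)‑oxiran‑2‑yl]cyclohexan‑6‑one | C[C@@]1([C@@H]2CO2)[C@H](O)[C@H](O)[C@@H](C(=C)COCc2ccc(OC)cc2)C(=O)[C@H]1C(=C)COCc1ccc(OC)cc1 | intermediate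
23 | 6β,8α,9α‑triol from 22 | C[C@@]1([C@@H]2CO2)[C@H](O)[C@H](O)[C@@H](C(=C)COCc2ccc(OC)cc2)[C@@H](O)[C@H]1C(=C)COCc1ccc(OC)cc1 | intermediate
24 | 8,9‑O‑phenylboronate of 23 | C[C@@]1([C@@H]2CO2)[C@@H]3OB(c4ccccc4)O[C@@H]3[C@@H](C(=C)COCc2ccc(OC)cc2)[C@@H](O)[C@H]1C(=C)COCc1ccc(OC)cc1 | intermediate
25 | 6‑O‑triethylsilyl ether of 24 | C[C@@]1([C@@H]2CO2)[C@@H]3OB(c4ccccc4)O[C@@H]3[C@@H](C(=C)COCc2ccc(OC)cc2)[C@@H](O[Si](CC)(CC)CC)[C@H]1C(=C)COCc1ccc(OC)cc1 | intermediate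
26 | 6β‑(triethylsilyloxy)‑8α,9α‑diol with both PMB ethers | C[C@@]1([C@@H]2CO2)[C@H](O)[C@H](O)[C@@H](C(=C)COCc2ccc(OC)cc2)[C@@H](O[Si](CC)(CC)CC)[C@H]1C(=C)COCc1ccc(OC)cc1 | intermediate
27 | 5β,7β‑bis(3‑hydroxyprop‑1‑en‑2‑yl)‑6β‑(triethylsilyloxy)‑8α,9α‑diol | C[C@@]1([C@@H]2CO2)[C@H](O)[C@H](O)[C@@H](C(=C)CO)[C@@H](O[Si](CC)(CC)CC)[C@H]1C(=C)CO | intermediate
28 | 12,15‑dialdehyde from 27 | C[C@@]1([C@@H]2CO2)[C@H](O)[C@H](O)[C@@H](C(=C)C=O)[C@@H](O[Si](CC)(CC)CC)[C@H]1C(=C)C=O | intermediate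
29 | 8α,12‑lactol 15‑al | C[C@@]1([C@@H]2CO2)[C@H](O)[C@@H]3OC(O)C(=C)[C@H]3[C@@H](O[Si](CC)(CC)CC)[C@H]1C(=C)C=O | intermediate
30 | 9α‑hydroxy‑6β‑(triethylsilyloxy)‑1,2‑epoxy‑15‑oxoelema‑3,11(13)‑dien‑12,8α‑olide | C[C@@]1([C@@H]2CO2)[C@H](O)[C@@H]3OC(=O)C(=C)[C@H]3[C@@H](O[Si](CC)(CC)CC)[C@H]1C(=C)C=O | intermediate
31 | 9α‑methacrylate of 30 | C[C@@]1([C@@H]2CO2)[C@H](OC(=O)C(C)=C)[C@@H]3OC(=O)C(=C)[C@H]3[C@@H](O[Si](CC)(CC)CC)[C@H]1C(=C)C=O | intermediate
32 | CNP0124638.2: (1R,5R,6S,7S,8R,9S,10R)‑1,2‑epoxy‑6β‑hydroxy‑9α‑methacryloyloxy‑15‑oxoelema‑3,11(13)‑dien‑12,8α‑olide | C=C(C)C(=O)O[C@@H]1[C@@H]2OC(=O)C(=C)[C@H]2[C@@H](O)[C@@H](C(=C)C=O)[C@]1(C)[C@@H]1CO1 | target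

**Totals**
Total step count: 19. Longest linear sequence: 18 steps (4 → 32, steps 2–19).

**Steps most likely to fail, each with a fallback**

Step 8 (α′‑alkenylation next to the quaternary carbon) is the weakest step, in both yield and C5 configuration. The fallback brings the C5 side chain in with the dienophile and sets out from 3 and 6. Heck coupling (Pd(OAc)2, Bu4NCl, NaHCO3, DMF, 60 °C) gives (2E)‑4‑{[(4‑methoxybenzyl)oxy]methyl}‑2‑methylpenta‑2,4‑dienal F1. The Diels–Alder reaction of step 3 with diene 5 then gives the 5β‑substituted aldehyde F2, the side chain being trans to the formyl group by the E geometry of the dienophile. The chemistry of steps 4–6 gives the chlorohydrins F3, the chloromethyl ketone F4, the catechol borate F5, the (1R)‑chlorohydrin F6 and the oxiranyl cyclohexene F7. Allylic oxidation with CrO3·3,5‑dimethylpyrazole (CH2Cl2, −20 °C, chosen to spare the PMB ether) comes back to the route at 15.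

Step 12 (basic epoxidation) risks epimerisation or double‑bond migration at C5 of the β,γ‑unsaturated ketone and depends on hydroxyl direction. The fallback sets out from 20 and uses a boronic‑acid‑templated intramolecular oxa‑Michael addition (PhB(OH)2, Et3N cat., 4 Å sieves, toluene). The hemiboronate on O9 delivers oxygen to C8 on the same α face and gives the cyclic phenylboronate F8 of the dihydroxy ketone. Exchange with pinacol comes back to the route at 22, bypassing 21 and step 13.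

Step 15 (one‑pot transient boronate and silylation of a hindered axial alcohol) may give incomplete or unselective silylation. The fallback sets out from 23: 1,1′‑carbonyldiimidazole (toluene, 60 °C) closes the cis‑8,9‑diol to the cyclic carbonate F9, Et3SiOTf/2,6‑lutidine gives the 6‑O‑triethylsilyl carbonate F10, and K2CO3/MeOH methanolyses the carbonate and comes back to the route at 26.

**Further compounds**
F1 | step 8 | (2E)‑4‑{[(4‑methoxybenzyl)oxy]methyl}‑2‑methylpenta‑2,4‑dienal | O=C/C(C)=C/C(=C)COCc1ccc(OC)cc1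
F2 | step 8 | 5β‑[3‑(4‑methoxybenzyloxy)prop‑1‑en‑2‑yl]‑10α‑formyl‑10β‑methyl‑9α‑(tert‑butyldimethylsilyloxy)cyclohex‑7‑ene | C[C@@]1(C=O)[C@H](O[Si](C)(C)C(C)(C)C)C=CC[C@H]1C(=C)COCc1ccc(OC)cc1
F3 | step 8 | 10α‑(2‑chloro‑1‑hydroxyethyl) analogue of F2, both C1 epimers | C[C@@]1(C(O)CCl)[C@H](O[Si](C)(C)C(C)(C)C)C=CC[C@H]1C(=C)COCc1ccc(OC)cc1
F4 | step 8 | 10α‑(chloroacetyl) analogue of F2 | C[C@@]1(C(=O)CCl)[C@H](O[Si](C)(C)C(C)(C)C)C=CC[C@H]1C(=C)COCc1ccc(OC)cc1
F5 | step 8 | O‑(1,3,2‑benzodioxaborol‑2‑yl) ether of F6 | C[C@@]1([C@@H](OB2Oc3ccccc3O2)CCl)[C@H](O[Si](C)(C)C(C)(C)C)C=CC[C@H]1C(=C)COCc1ccc(OC)cc1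
F6 | step 8 | 10α‑[(1R)‑2‑chloro‑1‑hydroxyethyl] analogue of F2 | C[C@@]1([C@@H](O)CCl)[C@H](O[Si](C)(C)C(C)(C)C)C=CC[C@H]1C(=C)COCc1ccc(OC)cc1
F7 | step 8 | 10α‑[(2R)‑oxiran‑2‑yl] analogue of F2 | C[C@@]1([C@@H]2CO2)[C@H](O[Si](C)(C)C(C)(C)C)C=CC[C@H]1C(=C)COCc1ccc(OC)cc1
F8 | step 12 | 8,9‑O‑phenylboronate of ketone 22 | C[C@@]1([C@@H]2CO2)[C@@H]3OB(c4ccccc4)O[C@@H]3[C@@H](C(=C)COCc2ccc(OC)cc2)C(=O)[C@H]1C(=C)COCc1ccc(OC)cc1
F9 | step 15 | 8,9‑cyclic carbonate of triol 23 | C[C@@]1([C@@H]2CO2)[C@@H]3OC(=O)O[C@@H]3[C@@H](C(=C)COCc2ccc(OC)cc2)[C@@H](O)[C@H]1C(=C)COCc1ccc(OC)cc1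
F10 | step 15 | 6‑O‑triethylsilyl ether of F9 | C[C@@]1([C@@H]2CO2)[C@@H]3OC(=O)O[C@@H]3[C@@H](C(=C)COCc2ccc(OC)cc2)[C@@H](O[Si](CC)(CC)CC)[C@H]1C(=C)COCc1ccc(OC)cc1
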